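Count the leftover, not the product: in the alder run at 40.0 h, 18.0% of the charge is something other than left-handed product.

| flask | left-handed substrate | right-handed substrate | gas | temperature | remark | time |
|---|---|---|---|---|---|---|
| alder | 0.45 M | 0.45 M | 82 mM (held) | 0 °C | run made earlier |  |
| autumn | 0.30 M | 0.30 M | 82 mM (held) | 0 °C |  | 6.0 d |
| midnight | 0.30 M | 0.30 M | 82 mM (held) | −15 °C |  | 10 d |

- alder (time / h: left-handed product / %, left-handed substrate / %): 3.00: 14, 35; 6.00: 27, 32; 12.0: 44, 16; 25.0: 66, 13; 40.0: 82, 6

(each reading ± 2 percentage points)

- the winner by amount of left-handed product, in percent of the left-handed substrate and right-handed substrate together charged; "neither" if no more than 2 percentage points parts them (autumn / midnight / neither)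
- how much left-handed product is there at the end, in percent of the left-handed substrate and right-handed substrate together charged: autumn
- how much left-handed product is there at the end, in percent of the left-handed substrate and right-handed substrate together charged: midnight

- partner is single-handed; left-handed substrate and right-handed substrate are mirror images of each other, charged as a racemate, each of them at the stated concentration
- what was read earlier has a scatter of 2 percentage points, one standard deviation
- at the start none of the gas is in solution
- the earlier runs do not show what temperature does; that part of a forecast is a guess
- the handed part of partner does not stay in what it makes, so the products of the two hands are mirror images too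

Build the flask one process at a time. Take the main step first, partner with left-handed substrate: left-handed substrate is half of the charge, so left-handed product stops at that line. The last alder reading of 82% stands above it, so add the second process, the interconversion of the two substrates, which lets right-handed substrate feed the main step. With the gas held, assume partner steady, a pseudo-first-order case, and treat both substrates as one pool whose fraction left falls exponentially. The logarithm of charged over left, divided by the time, then gives 0.0429 h⁻¹, the clearing constant. Treat it as a reading: at 3.00 h it predicts 12.1% against the alder reading of 14%, a gap no wider than the scatter of 2 percentage points.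

Under that assumption the percentages do not depend on the charge, so over 6.0 d autumn keeps 0.208% and makes 99.8%. Now add the rest: a leak into right-handed product, unread in alder, lowers that figure by an amount I cannot size, so commit to just under it. For midnight the temperature is a guess: divide the constant by 6, and the reckoning gives 82.0% at 10 d, so autumn leads.

The forecast names autumn, with 96% for autumn and 84% for midnight, saying “Midnight is a guess”, and so stands below my autumn figure and above my midnight figure.

The simulation gives autumn, with 98.1% for autumn and 79.0% for midnight.

    partner + left-handed substrate → left-handed product (k = 4.31 × 10⁻⁴ M⁻¹ s⁻¹, Ea = 66.0 kJ mol⁻¹)
    partner + right-handed substrate → right-handed product (k = 3.57 × 10⁻⁶ M⁻¹ s⁻¹, Ea = 83.0 kJ mol⁻¹)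
    left-handed substrate ⇌ right-handed substrate (k = 1.85 × 10⁻⁵ s⁻¹, Ea = 82.0 kJ mol⁻¹)
    gas ⇌ partner, rate k4*(csat - [partner]) (kL = 0.00322 s⁻¹)
    partner → decomposed reagent (k = 1.79 × 10⁻⁴ s⁻¹, Ea = 76.0 kJ mol⁻¹)
    (constants at 0 °C)

Take the fraction left again: the autumn conversion of 99.6% gives a clearing constant of 0.0387 h⁻¹, and the midnight conversion of 79.9% gives 0.006690 h⁻¹, a factor of 5.78 lower. Temperature is the main reason for the midnight shortfall: the midnight flask gives 79.0%, and without the temperature difference 98.5%, a gain of 19 points, which is 93% of what is missing. Carried to the neighbour, the midnight flask read at 4.0 d, the midnight constant leaves 52.6%, and that flask holds 46.5% of the two substrates.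

The earlier runs and the new flask were computed from invented constants; the scatter is artificial.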